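- Start from the target, the large number here: the last south reading gives 43 % of target against 3 % of side product. That side reading stands 1.50 scatters above zero, so a share of target (the selectivity) taken from it is loose.

| flask | substrate | reagent | temperature | remark | time |
|---|---|---|---|---|---|
| west | 0.086 M | 3 equiv | 85 °C | run made earlier |  |
| south | 0.39 M | 3 equiv | 100 °C | run made earlier |  |
| zeta | 0.50 M | 3.00 equiv | 100 °C |  | 2.0 h |
| delta | 0.12 M | 3.00 equiv | 100 °C |  | 0.50 h |

west run (percent of the substrate charged)

| time / h | target / % | side product / % | substrate / % |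
|---|---|---|---|
| 0.167 | 3 | 0 | 95 |
| 0.417 | 6 | 0 | 87 |
| 0.833 | 8 | 0 | 74 |
| 1.33 | 10 | 0 | 62 |
| 2.00 | 20 | 0 | 52 |
| 3.00 | 20 | 1 | 38 |

south run (percent of the substrate charged)

| time / min | target / % | side product / % | substrate / % |
|---|---|---|---|
| 6.00 | 14 | 0 | 59 |
| 10.0 | 16 | 2 | 47 |
| 15.0 | 25 | 2 | 30 |
| 25.0 | 29 | 0 | 15 |
| 40.0 | 34 | 0 | 11 |
| 60.0 | 39 | 4 | 3 |
| 80.0 | 43 | 3 | 3 |

(readings scatter by 2 percentage points)

- the winner by share of target in all that became target or side product; "neither" if no more than 2 percentage points parts them (zeta / delta / neither)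
- share of target in all that became target or side product, zeta
- share of target in all that became target or side product, delta

- the numbers in the tables scatter by 2 percentage points (one standard deviation)
- where the amount of substrate changes, what is given in equivalents or mol% on it follows

- So pool the south run: its readings add up to 11.0 % of side product and 200 % of target, which gives 0.0550. Call this ρ, the side-to-target ratio: side product per target.
- The scatter of that sum carries into ρ as 0.0265.
- The share is 1/(1+ρ), so 94.8 %, with a band from 92.5 % to 97.2 %. That band is wider than the margin.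
- You carry ρ to both flasks and commit to 94.8 % for zeta and for delta, hence neither.
- One weak link is carrying ρ across time, so split the south run. The first 4 readings give 0.0476, the last 3 give 0.0603, and their gap lies inside the scatter of ρ. This split stands at the single south concentration of 0.39 M, so it does not test the other link, carrying ρ to the concentrations of zeta and delta.
- The forecast differs from this reckoning: 91 % for zeta, 96 % for delta, winner delta, on the ground that the side product “is near noise level and appears late or at higher concentration”.
- The flasks give 97.8 % for zeta and 97.9 % for delta, so the answer is neither: they part by 0.1 percentage points, less than the margin.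

    intermediate B ⇌ intermediate C (K = 0.750, k = 0.00121 s⁻¹, Ea = 116 kJ mol⁻¹, ΔH = −8.00 kJ mol⁻¹)
    substrate + reagent → target (k = 3.79 × 10⁻⁴ M⁻¹ s⁻¹, Ea = 80.0 kJ mol⁻¹)
    substrate ⇌ intermediate A (K = 2.23, k = 2.06 × 10⁻⁵ s⁻¹, Ea = 120 kJ mol⁻¹, ΔH = −22.0 kJ mol⁻¹)
    intermediate A → side product (k = 1.45 × 10⁻⁴ s⁻¹, Ea = 128 kJ mol⁻¹)
    2 substrate → homo dimer (k = 0.00126 M⁻¹ s⁻¹, Ea = 94.0 kJ mol⁻¹)
    substrate + reagent ⇌ intermediate B (K = 1.50 M⁻¹, k = 2.31 × 10⁻⁴ M⁻¹ s⁻¹, Ea = 72.0 kJ mol⁻¹, ΔH = −3.00 kJ mol⁻¹)
    (constants at 100 °C)

- Taken from the amounts at the asked time, ρ is 0.0221 in zeta and 0.0211 in delta, and 1/(1+ρ) returns the shares above. Now take the neighbour, the same flask as zeta run at 125 °C: it holds 3.98 % of side product against 47.5 % of target. Its ρ is 0.0837, which is 3.79 times that of zeta, and its share is 92.3 %.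

The earlier runs and the new flask come from a simulation on assumed constants, and the scatter is random.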